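## Analysis of the target

Target 17 is a daucane-type sesquiterpenoid ester: a cyclopentanone (C1–C5) fused along the C1–C5 bond to a cycloheptene (C1, C5–C10). The numbering used throughout is: C1 quaternary ring-fusion carbon with a methyl group, C2 ketone, C3 CH2, C4 carbinol carbon with OH and isopropyl, C5 ring-fusion CH, C6 CH–O(4-methoxybenzoyl), C7 CH2, C8 methyl-bearing alkene carbon, C9 alkene CH, C10 CH2.

The four stereocentres C1 (R), C4 (R), C5 (S) and C6 (S) are contiguous. The C1 methyl and the C4 hydroxyl lie on one face (β); H5 and the C6 oxygen lie on the other (α). The ring fusion is therefore trans, isopropyl is cis to H5, and O4/O6 are 1,3-anti.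

The sensitive groups are the β-hydroxy ketone C2–C3–C4 (retro-aldol, dehydration to a cyclopentenone), the aryl ester, and the C8=C9 bond, which sits β,γ to C6 and can move into conjugation in any C6 ketone precursor. The synthesis is hard because the ring-fusion methine C5 is flanked by two fully substituted carbons (C1, C4) on a seven-membered ring, and because the three oxygens at C2, C4 and C6 must end up at three different oxidation or acylation states.

The feature that the key step uses: ring atoms C5–C10 carry oxygen at C6 and methyl at C8, which is the substitution pattern of 3-methylphenol (1) with a carbon substituent ortho to O and para to CH3. The seventh ring atom C1 is a quaternary carbon bonded to C5 and C10 and α to the C2 ketone, i.e. the carbene carbon of an α-diazo ketone inserted into one C–C bond of that benzene ring. C4 is then a benzylic carbinol.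

## Retrosynthetic reasoning

**C6–O acyl bond.** 17 is cut to diol 15 and acid chloride 16. Only the secondary C6 hydroxyl should react, the tertiary C4 hydroxyl being inert. The ester is put on last so that it never meets hydride, fluoride or the chromium catalyst (which would bind its anisole ring).

**C6–H bond.** 15 goes back to ketone 14. The forward step must add hydride to the β-face of C6 and must not touch C2. The free C4 hydroxyl, 1,3 to C6 on the same face, is used to deliver the hydride.

**C7–H and C10–H bonds.** 14 goes back to dienone 13 by removing H2 from C7 and C10. The forward step is a 1,4-addition of hydrogen across the ring diene C7=C8–C9=C10, which leaves the double bond at C8=C9. No stereocentre is involved.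

**C5–H bond and two O–Si bonds.** 13 goes back to the silylene-bridged trienol ether 12. The forward step unmasks the C6 ketone and the C4 hydroxyl together and sets the ring fusion by protonation at C5.

**C1–C5 and C1–C10 (key disconnection).** Taking C1 out of the seven-membered ring of 12 leaves a benzene ring, so 12 goes back (through valence isomer 11) to aryl diazo ketone 10. This is cut here and not at C8=C9 or C5–C6 because it removes both rings and the quaternary centre at once and leaves a flat arene with one side chain. The forward step must choose the C5–C10 bond over C5–C6, the arene face that gives C1-methyl cis to O4, and arene addition over C–H insertion and hydride shift.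

**Diazo group, C1–CH3 and the C2 oxygen.** 10 goes back to ethyl ketone 8 (diazo transfer), 8 to methyl ketone 7 (one methyl electrophile) and 7 to terminal alkene 6 (alkene oxidation). These are functional-group steps on a side chain whose only stereocentre, C4, is quaternary and cannot epimerise.

**Two O–Si bonds.** 6 goes back to phenol–carbinol 5. The silylene is more than protection: it ties O4 to O6 in a six-membered ring coplanar with the arene, and that is the control element of the key step.

**C3–C4 bond.** 5 is cut to ketone 4 and an allyl nucleophile. This sets C4, the only reagent-controlled stereocentre. C1 (key step), C5 (protonation) and C6 (directed reduction) are then relayed from it.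

**Aryl–C4 bond.** 4 goes back through ester 3 to 1 and 2 by an ortho-acyl migration. Compound 1 supplies C5–C10, the C8 methyl and O6; 2 supplies C4, the isopropyl group and O4.

## Alternatives that were turned down

**Alternative 1:** the textbook route, ring-closing metathesis at C8=C9. The forward key step would be Ru-catalysed closure of diene A1, a cyclopentanone carrying the allyl group on C1 and the 1-acyloxy-3-methylbut-3-enyl chain on C5. It was turned down because the metathesis forms one non-stereogenic bond and every stereocentre has to be made beforehand. C1 would need an asymmetric allylic alkylation, C5/C6 an aldol at a methine flanked by two fully substituted carbons, and C4 an organometallic addition to one carbonyl of a 1,3-dione that must first be differentiated. That is well over fifteen steps, with the β-hydroxy ketone carried through most of them.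

**Alternative 2:** a (4+3) cycloaddition by vinylcarbene cyclopropanation and divinylcyclopropane rearrangement, forming C7–C8 and C1–C10. The forward key step would combine siloxydiene A2 (a 3-(1-siloxyvinyl)cyclopentenone) with a vinyldiazoacetate under a chiral rhodium catalyst to give cycloadduct A3. It puts C8=C9 and the C6 enol ether in the right places, but it was turned down for three reasons. The carbene carbon C8 must carry an ester, which then has to be reduced to the C8 methyl in the presence of two ketones. The Cope step must form the quaternary C1 through a boat transition state with the C1 methyl pointing inward. A2 already contains the C4 carbinol, which is harder to make enantiopure on a cyclopentenone than on an aryl ketone and must be matched to the catalyst-controlled cyclopropane.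

**Alternative 3:** late aldol closure of the cyclopentanone (C3–C4) from cycloheptene 1,4-diketone A4, with C4 set under thermodynamic control. The forward key step would be enolisation of the methyl ketone and addition to the isobutyryl ketone. It was turned down because it only moves the problem: A4 has the quaternary C1 next to the C5 methine and the C6 ester on a seven-membered ring, and no cycloaddition delivers that pattern (an oxyallyl (4+3) would put the oxygen on C5). The ring closure would also run under base, next to an ester and with dehydration of the aldol as the thermodynamic sink.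

Key step: step 7

Assumption: the (S,S)-allylsilane is taken to give the (R)-carbinol 5; if the sense of induction on ketone 4 is the opposite, the (R,R)-reagent is used and nothing else changes.

## Route

Step 1
Reactants: 1 m-cresol (3-methylphenol); 2 isobutyryl chloride (2-methylpropanoyl chloride)
Product: 4 1-(2-hydroxy-4-methylphenyl)-2-methylpropan-1-one, via m-tolyl isobutyrate 3 (not isolated)
Conditions: neat, 60 °C (HCl off); then AlCl3 (1.5 equiv), 150 °C; aq. HCl work-up
Reagents that add atoms: none
Why: O-acylation followed by a Lewis acid-mediated ortho-Fries rearrangement at high temperature; the acyl group goes to the ortho position para to the methyl group (the other ortho site is flanked by the methyl group), and the chelated ortho-hydroxy ketone is the thermodynamic product.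

Step 2
Reactants: 4 1-(2-hydroxy-4-methylphenyl)-2-methylpropan-1-one
Product: 5 2-[(3R)-3-hydroxy-2-methylhex-5-en-3-yl]-5-methylphenol
Conditions: (S,S)-allylchlorosilane reagent (1.5 equiv), toluene, 40 °C; then 1 M HCl, EtOAc, 0 °C
Reagents that add atoms: (3aS,7aS)-2-allyl-1,3-bis(4-bromobenzyl)-2-chlorooctahydro-1H-1,3,2-benzodiazasilole, C=CC[Si]1(Cl)N(Cc2ccc(Br)cc2)[C@H]2CCCC[C@@H]2N1Cc1ccc(Br)cc1
Why: Phenol-directed asymmetric allylation of a hindered 2-hydroxyaryl ketone with a strained chiral allylsilane: the phenol displaces chloride at silicon, the Lewis acidic silicon activates the ketone in this chelate, and the allyl group is transferred through a closed six-membered transition state whose face is fixed by the diamine. This forms C3–C4 and sets C4 (R), the only reagent-controlled stereocentre of the route.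

Step 3
Reactants: 5 2-[(3R)-3-hydroxy-2-methylhex-5-en-3-yl]-5-methylphenol
Product: 6 (4R)-4-allyl-2,2-di-tert-butyl-4-isopropyl-7-methyl-4H-1,3,2-benzodioxasiline
Conditions: tBu2Si(OTf)2 (1.2 equiv), 2,6-lutidine (3 equiv), CH2Cl2, 0 °C to rt
Reagents that add atoms: di-tert-butylsilyl bis(trifluoromethanesulfonate), CC(C)(C)[Si](OS(=O)(=O)C(F)(F)F)(OS(=O)(=O)C(F)(F)F)C(C)(C)C
Why: Silylene formation across the phenol and the tertiary alcohol gives a six-membered dioxasiline; it removes both O–H bonds (no O–H insertion, no o-quinone methide) and holds the C4–O bond in the plane of the arene, which later forces the side chain and the isopropyl group onto opposite faces.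

Step 4
Reactants: 6 (4R)-4-allyl-2,2-di-tert-butyl-4-isopropyl-7-methyl-4H-1,3,2-benzodioxasiline
Product: 7 1-[(4R)-2,2-di-tert-butyl-4-isopropyl-7-methyl-4H-1,3,2-benzodioxasilin-4-yl]propan-2-one
Conditions: PdCl2 (10 mol %), CuCl (1 equiv), O2 (1 atm), DMF/H2O 7:1, rt
Reagents that add atoms: water, O
Why: Tsuji–Wacker oxidation of the terminal alkene gives the methyl ketone with Markovnikov regiochemistry; the arene, the silylene and the quaternary centre are inert.

Step 5
Reactants: 7 1-[(4R)-2,2-di-tert-butyl-4-isopropyl-7-methyl-4H-1,3,2-benzodioxasilin-4-yl]propan-2-one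
Product: 8 1-[(4R)-2,2-di-tert-butyl-4-isopropyl-7-methyl-4H-1,3,2-benzodioxasilin-4-yl]butan-2-one
Conditions: LDA (1.1 equiv), THF, −78 °C; MeI (1.5 equiv), −78 to −40 °C
Reagents that add atoms: iodomethane, CI
Why: Kinetic deprotonation with LDA takes place at the methyl group and not at the neopentyl C3 methylene, and alkylation of this enolate gives the ethyl ketone that carries the future C1 and its methyl group.

Step 6
Reactants: 8 1-[(4R)-2,2-di-tert-butyl-4-isopropyl-7-methyl-4H-1,3,2-benzodioxasilin-4-yl]butan-2-one
Product: 10 3-diazo-1-[(4R)-2,2-di-tert-butyl-4-isopropyl-7-methyl-4H-1,3,2-benzodioxasilin-4-yl]butan-2-one, via trifluoroacetyl diketone 9 (not isolated)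
Conditions: LiHMDS (1.1 equiv), THF, −78 °C; CF3CO2CH2CF3 (1.2 equiv); aq. HCl quench; then MsN3 (1.5 equiv), Et3N (1.5 equiv), H2O (1 equiv), MeCN, rt
Reagents that add atoms: methanesulfonyl azide, CS(=O)(=O)N=[N+]=[N-] (the diazo nitrogens of 10); 2,2,2-trifluoroethyl trifluoroacetate, O=C(OCC(F)(F)F)C(F)(F)F (the trifluoroacetyl group of 9, lost again)
Why: Detrifluoroacetylative diazo transfer: the kinetic enolate on the ethyl side is C-acylated to the activated diketone 9, and diazo transfer from the sulfonyl azide with loss of the trifluoroacetyl group puts the diazo group on C1 only; the hindered C3 methylene is not enolised.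

Step 7
Reactants: 10 3-diazo-1-[(4R)-2,2-di-tert-butyl-4-isopropyl-7-methyl-4H-1,3,2-benzodioxasilin-4-yl]butan-2-one
Product: 12 (3R,8aR)-3,4-[(di-tert-butylsilanediyl)bis(oxy)]-3-isopropyl-6,8a-dimethyl-3,8a-dihydroazulen-1(2H)-one, via norcaradiene 11 (not isolated)
Conditions: Rh2(OAc)4 (1 mol %), CH2Cl2 (0.01 M, slow addition of 10), 40 °C
Reagents that add atoms: none
Why: Intramolecular Buchner reaction: rhodium(II) converts 10 with loss of N2 into a metal carbene at C1, which adds to the C5–C10 π-bond of the arene to give norcaradiene 11 (C1–C5–C10 cyclopropane), and 11 opens by disrotatory 6π electrocyclic cleavage of the C5–C10 bond to cycloheptatriene 12. The closest known reaction type is the rhodium- or copper-catalysed cyclisation of 2-diazo-5-arylpentan-3-ones to 8a-methyl-3,4-dihydroazulen-1(8aH)-ones. The cyclopentanone ring closes by C1–C5 bond formation (carbene addition at the ipso carbon, a 5-exo-type closure completed as a [2+1] cycloaddition), and the seven-membered ring is made by one-carbon expansion of the benzene ring (C1 inserted between C5 and C10). The new quaternary stereocentre C1 is controlled by C4: the silylene holds O4 in the arene plane, so the side chain (C3) and the isopropyl group lie on opposite faces and the carbene can only reach the face anti to isopropyl, which places the C1 methyl cis to O4 as in the target. Site selectivity for C5–C10 over C5–C6 follows from the oxygen substituent and the fused silylene ring at C6. Chemoselectivity over 1,2-hydride shift from the C1 methyl and over 1,5-C–H insertion into the isopropyl methine rests on the proximity of the electron-rich arene, on high dilution, and on deactivation of that methine by the adjacent oxygen-bearing quaternary carbon. C1 carries no hydrogen, so 12 cannot tautomerise, and acid is excluded to avoid rearomatisation through 11.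

Step 8
Reactants: 12 (3R,8aR)-3,4-[(di-tert-butylsilanediyl)bis(oxy)]-3-isopropyl-6,8a-dimethyl-3,8a-dihydroazulen-1(2H)-one
Product: 13 (3R,3aR,8aR)-3-hydroxy-3-isopropyl-6,8a-dimethyl-2,3,3a,8a-tetrahydroazulene-1,4-dione
Conditions: TBAF (3 equiv), AcOH (3 equiv), THF, −20 to 20 °C
Reagents that add atoms: none
Why: Fluoride cleaves the silyl enol ether bond first, and the enolate is protonated at C5 from the convex α-face, anti to the C1 methyl and to the fluorosilyloxy group still on O4; this gives the trans fusion, which should also be the thermodynamic one (isopropyl cis to H5, O4–H···O6 hydrogen bond), and the second Si–O cleavage frees the C4 hydroxyl. The acetic acid buffer keeps the tertiary alkoxide protonated (no retro-aldol, no E1cB), and once C5 is sp3 the norcaradiene path to an aromatic ring is closed.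

Step 9
Reactants: 13 (3R,3aR,8aR)-3-hydroxy-3-isopropyl-6,8a-dimethyl-2,3,3a,8a-tetrahydroazulene-1,4-dione
Product: 14 (3R,3aR,8aR)-3-hydroxy-3-isopropyl-6,8a-dimethyl-2,3,3a,5,8,8a-hexahydroazulene-1,4-dione
Conditions: (η6-naphthalene)Cr(CO)3 (20 mol %), H2 (50 bar), acetone, 25–40 °C
Reagents that add atoms: none
Why: (Arene)Cr(CO)3-catalysed 1,4-hydrogenation of a conjugated s-cis diene: both hydrogens go to the termini C7 and C10 and the double bond is left at C8=C9, as in the target. The C6 enone unit is s-trans in the ring and cannot be reduced in this mode, isolated ketones and alkenes are inert to this catalyst, and no stereocentre is formed.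

Step 10
Reactants: 14 (3R,3aR,8aR)-3-hydroxy-3-isopropyl-6,8a-dimethyl-2,3,3a,5,8,8a-hexahydroazulene-1,4-dione
Product: 15 (3R,3aS,4S,8aR)-3,4-dihydroxy-3-isopropyl-6,8a-dimethyl-3,3a,4,5,8,8a-hexahydroazulen-1(2H)-one
Conditions: Me4NBH(OAc)3 (5 equiv), MeCN/AcOH 1:1, −30 °C
Reagents that add atoms: none
Why: Hydroxyl-directed reduction of a β-hydroxy ketone (Evans–Saksena conditions): the borohydride exchanges an acetate for the C4 hydroxyl and delivers hydride through a six-membered chair transition state to the β-face of C6, giving the 1,3-anti (6α) alcohol. The reagent does not reduce ketones intermolecularly at this temperature, and C2 is shielded on both faces by the quaternary C1 and could only be reached through a strained bridged transition state.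

Step 11
Reactants: 15 (3R,3aS,4S,8aR)-3,4-dihydroxy-3-isopropyl-6,8a-dimethyl-3,3a,4,5,8,8a-hexahydroazulen-1(2H)-one; 16 4-methoxybenzoyl chloride
Product: 17 (3R,3aS,4S,8aR)-3-hydroxy-3-isopropyl-6,8a-dimethyl-1-oxo-1,2,3,3a,4,5,8,8a-octahydroazulen-4-yl 4-methoxybenzoate
Conditions: 16 (1.5 equiv), Et3N (3 equiv), DMAP (0.2 equiv), CH2Cl2, 0 °C to rt
Reagents that add atoms: none
Why: DMAP-catalysed acylation (nucleophilic catalysis) of the secondary C6 alcohol; the tertiary C4 alcohol is too hindered to react, and the mild base leaves the β-hydroxy ketone intact.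

## Compound list

1 | m-cresol (3-methylphenol) | Cc1cccc(O)c1 | starting material
2 | isobutyryl chloride | CC(C)C(Cl)=O | starting material
3 | m-tolyl isobutyrate | CC(C)C(=O)Oc1cccc(C)c1 | intermediate
4 | 1-(2-hydroxy-4-methylphenyl)-2-methylpropan-1-one | CC(C)C(=O)c1ccc(C)cc1O | intermediate
5 | 2-[(3R)-3-hydroxy-2-methylhex-5-en-3-yl]-5-methylphenol | C=CC[C@@](O)(C(C)C)c1ccc(C)cc1O | intermediate
6 | (4R)-4-allyl-2,2-di-tert-butyl-4-isopropyl-7-methyl-4H-1,3,2-benzodioxasiline | C=CC[C@@](O1)(C(C)C)c2ccc(C)cc2O[Si]1(C(C)(C)C)C(C)(C)C | intermediate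
7 | 1-[(4R)-2,2-di-tert-butyl-4-isopropyl-7-methyl-4H-1,3,2-benzodioxasilin-4-yl]propan-2-one | CC(=O)C[C@@](O1)(C(C)C)c2ccc(C)cc2O[Si]1(C(C)(C)C)C(C)(C)C | intermediate
8 | 1-[(4R)-2,2-di-tert-butyl-4-isopropyl-7-methyl-4H-1,3,2-benzodioxasilin-4-yl]butan-2-one | CCC(=O)C[C@@](O1)(C(C)C)c2ccc(C)cc2O[Si]1(C(C)(C)C)C(C)(C)C | intermediate
9 | 1,1,1-trifluoro-3-methyl-5-[(4R)-2,2-di-tert-butyl-4-isopropyl-7-methyl-4H-1,3,2-benzodioxasilin-4-yl]pentane-2,4-dione (C3 of the dione not defined) | CC(C(=O)C(F)(F)F)C(=O)C[C@@](O1)(C(C)C)c2ccc(C)cc2O[Si]1(C(C)(C)C)C(C)(C)C | intermediate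
10 | 3-diazo-1-[(4R)-2,2-di-tert-butyl-4-isopropyl-7-methyl-4H-1,3,2-benzodioxasilin-4-yl]butan-2-one | CC(=[N+]=[N-])C(=O)C[C@@](O1)(C(C)C)c2ccc(C)cc2O[Si]1(C(C)(C)C)C(C)(C)C | intermediate
11 | norcaradiene valence isomer of 12 (cyclopropane C1–C5–C10, diene C6=C7–C8=C9, silylene across O4/O6) | CC(C)(C)[Si]1(C(C)(C)C)OC2=CC(C)=C[C@@H]3[C@@]4(C)C(=O)C[C@@](O1)(C(C)C)[C@@]234 | intermediate
12 | (3R,8aR)-3,4-[(di-tert-butylsilanediyl)bis(oxy)]-3-isopropyl-6,8a-dimethyl-3,8a-dihydroazulen-1(2H)-one | CC(C)(C)[Si]1(C(C)(C)C)OC2=C3[C@](O1)(C(C)C)CC(=O)[C@]3(C)C=CC(C)=C2 | intermediate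
13 | (3R,3aR,8aR)-3-hydroxy-3-isopropyl-6,8a-dimethyl-2,3,3a,8a-tetrahydroazulene-1,4-dione | O=C1C=C(C)C=C[C@@]2(C)C(=O)C[C@@](O)(C(C)C)[C@H]12 | intermediate
14 | (3R,3aR,8aR)-3-hydroxy-3-isopropyl-6,8a-dimethyl-2,3,3a,5,8,8a-hexahydroazulene-1,4-dione | O=C1CC(C)=CC[C@@]2(C)C(=O)C[C@@](O)(C(C)C)[C@H]12 | intermediate
15 | (3R,3aS,4S,8aR)-3,4-dihydroxy-3-isopropyl-6,8a-dimethyl-3,3a,4,5,8,8a-hexahydroazulen-1(2H)-one | O[C@H]1CC(C)=CC[C@@]2(C)C(=O)C[C@@](O)(C(C)C)[C@H]12 | intermediate
16 | 4-methoxybenzoyl chloride | COc1ccc(C(Cl)=O)cc1 | starting material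
17 | (3R,3aS,4S,8aR)-3-hydroxy-3-isopropyl-6,8a-dimethyl-1-oxo-1,2,3,3a,4,5,8,8a-octahydroazulen-4-yl 4-methoxybenzoate | COc1ccc(C(=O)O[C@H]2CC(C)=CC[C@@]3(C)C(=O)C[C@@](O)(C(C)C)[C@H]23)cc1 | target

## Step count and least certain steps

Total step count: 11. Longest linear sequence: 11 steps, from 1 to 17.

**Step 7 (key step).** The carbene may be consumed by 1,2-hydride shift from the C1 methyl group or by 1,5-insertion into the isopropyl C–H bond before it reaches the arene, because the silylene ring limits the conformations in which C1 sits over the C5–C10 bond. The fallback leaves the route at methyl ketone 7. Its kinetic enolate is trifluoroacetylated to the activated diketone F1 (not isolated) and converted by the same diazo transfer into the terminal diazo ketone F2. This acceptor-only carbene has no β-hydrogen and belongs to the best-studied class for this ring expansion. Rhodium(II) acetate should take it through the norcaradiene F3 to the C1-unsubstituted trienol ether F4. Deprotonation of F4 at C1 with LiHMDS at −78 °C and alkylation with iodomethane anti to the isopropyl group then installs the quaternary methyl and returns to the route at 12.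

**Step 8.** Two processes threaten this step: loss of the tertiary oxygen by β-elimination or retro-aldol opening under the basic fluoride, and protonation of the enolate from the β-face, which would give the cis ring fusion. The fallback sets out from 12 and stages the unmasking. One equivalent of TBAF/AcOH at −40 °C opens only the enol Si–O bond and gives the fluorosilyl ether dienone F5; the tertiary oxygen stays masked, no alkoxide is formed, and the bulky silyl group on the β-face directs the proton to the α-face. F5 is hydrogenated under the conditions of step 9 to the fluorosilyl ether enone F6. The silyl group is then removed with HF·pyridine, which comes back to the route at 14.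

**Step 9.** The C8=C9 double bond of the product may drift into conjugation with the C6 ketone during or after the hydrogenation, and hydrogen transfer to the diene next to the quaternary C1 may be slow. The fallback sets out from 13 and changes what is hydrogenated. The directed reduction of step 10 is applied first to the dienone to give the dienediol F7. Its diene is then reduced 1,4 with the same chromium catalyst, so a deconjugated ketone is never formed. This returns to the route at 15.

**Step 10.** Hydride may also be delivered to C2, since both ketones are β to the C4 hydroxyl. Ligand exchange at the hindered tertiary hydroxyl may also be slow, so that undirected attack from the α-face competes. The fallback sets out from 14 and uses steric control instead of direction. L-Selectride at −78 °C should attack the less shielded C6 carbonyl from the α-face and give the 6β-alcohol F8. A Mitsunobu esterification of F8 with 4-methoxybenzoic acid (PPh3, DIAD) then inverts C6 and installs the ester in one operation, which reaches the route again at 17.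

## Further compounds

F1 | step 7 | 1,1,1-trifluoro-5-[(4R)-2,2-di-tert-butyl-4-isopropyl-7-methyl-4H-1,3,2-benzodioxasilin-4-yl]pentane-2,4-dione | O=C(CC(=O)C(F)(F)F)C[C@@](O1)(C(C)C)c2ccc(C)cc2O[Si]1(C(C)(C)C)C(C)(C)C
F2 | step 7 | 1-diazo-3-[(4R)-2,2-di-tert-butyl-4-isopropyl-7-methyl-4H-1,3,2-benzodioxasilin-4-yl]propan-2-one | [N-]=[N+]=CC(=O)C[C@@](O1)(C(C)C)c2ccc(C)cc2O[Si]1(C(C)(C)C)C(C)(C)C
F3 | step 7 | norcaradiene valence isomer of F4 (C1–H, cyclopropane C1–C5–C10) | CC(C)(C)[Si]1(C(C)(C)C)OC2=CC(C)=C[C@@H]3[C@H]4C(=O)C[C@@](O1)(C(C)C)[C@@]234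
F4 | step 7 | (3R,8aR)-3,4-[(di-tert-butylsilanediyl)bis(oxy)]-3-isopropyl-6-methyl-3,8a-dihydroazulen-1(2H)-one | CC(C)(C)[Si]1(C(C)(C)C)OC2=C3[C@](O1)(C(C)C)CC(=O)[C@@H]3C=CC(C)=C2
F5 | step 8 | (3R,3aR,8aR)-3-{[di-tert-butyl(fluoro)silyl]oxy}-3-isopropyl-6,8a-dimethyl-2,3,3a,8a-tetrahydroazulene-1,4-dione | O=C1C=C(C)C=C[C@@]2(C)C(=O)C[C@@](O[Si](F)(C(C)(C)C)C(C)(C)C)(C(C)C)[C@H]12
F6 | step 8 | (3R,3aR,8aR)-3-{[di-tert-butyl(fluoro)silyl]oxy}-3-isopropyl-6,8a-dimethyl-2,3,3a,5,8,8a-hexahydroazulene-1,4-dione | O=C1CC(C)=CC[C@@]2(C)C(=O)C[C@@](O[Si](F)(C(C)(C)C)C(C)(C)C)(C(C)C)[C@H]12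
F7 | step 9 | (3R,3aS,4S,8aR)-3,4-dihydroxy-3-isopropyl-6,8a-dimethyl-3,3a,4,8a-tetrahydroazulen-1(2H)-one | O[C@H]1C=C(C)C=C[C@@]2(C)C(=O)C[C@@](O)(C(C)C)[C@H]12
F8 | step 10 | (3R,3aS,4R,8aR)-3,4-dihydroxy-3-isopropyl-6,8a-dimethyl-3,3a,4,5,8,8a-hexahydroazulen-1(2H)-one | O[C@@H]1CC(C)=CC[C@@]2(C)C(=O)C[C@@](O)(C(C)C)[C@H]12
A1 | alternative 1 | metathesis diene: (1S)-1-[(1S,2R,5R)-5-allyl-2-hydroxy-2-isopropyl-5-methyl-4-oxocyclopentyl]-3-methylbut-3-enyl 4-methoxybenzoate | COc1ccc(C(=O)O[C@@H](CC(C)=C)[C@H]2[C@](O)(C(C)C)CC(=O)[C@]2(C)CC=C)cc1
A2 | alternative 2 | (4R)-3-{1-[(tert-butyldimethylsilyl)oxy]vinyl}-4-hydroxy-4-isopropyl-2-methylcyclopent-2-en-1-one | C=C(O[Si](C)(C)C(C)(C)C)C1=C(C)C(=O)C[C@@]1(O)C(C)C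
A3 | alternative 2 | cycloadduct: methyl (3R,8aR)-4-[(tert-butyldimethylsilyl)oxy]-3-hydroxy-3-isopropyl-8a-methyl-1-oxo-1,2,3,5,8,8a-hexahydroazulene-6-carboxylate | COC(=O)C1=CC[C@@]2(C)C(=O)C[C@@](O)(C(C)C)C2=C(O[Si](C)(C)C(C)(C)C)C1
A4 | alternative 3 | (1S,2S,3R)-3-acetyl-2-isobutyryl-3,5-dimethylcyclohept-5-en-1-yl 4-methoxybenzoate | COc1ccc(C(=O)O[C@H]2CC(C)=CC[C@@](C)(C(C)=O)[C@@H]2C(=O)C(C)C)cc1
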